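**Retrosynthetic overview**
- The target is opened to an acyclic hydroxy‑ynone/enaminone that already carries the linoleate on the quaternary carbon. One acid‑triggered cascade closes the carbocycle first (C8a–C4a, 6‑endo‑dig conjugate addition) and then the pyran (O2–C1, displacement of Me2NH); the carbocycle is never aromatic.
- The acyclic precursor comes from a lithium acetylide (silyl‑protected (R)‑pent‑4‑yn‑2‑ol, which supplies C3) opening a lactate‑derived dioxolanone at its lactone carbonyl (C5–C6 bond). Pivaldehyde is lost and the tertiary alkoxide is trapped with linoleoyl chloride.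
- The dioxolanone comes from (R)‑lactic acid and pivaldehyde. C‑acylation of its enolate with (E)‑3‑ethoxyacryloyl chloride sets C7, and OEt/NMe2 exchange gives the enaminone arm (C8, C8a, C1).

Assumption: the target is read as the (3R,7R) isomer (atom labels C1–C8a follow isochromene numbering); (R)‑lactic acid and (R)‑pent‑4‑yn‑2‑ol are bought as single enantiomers.

**Step 1**
Reactants: 1 (R)‑lactic acid; 2 pivaldehyde
Product: 3 (2R,5R)‑2‑tert‑butyl‑5‑methyl‑1,3‑dioxolan‑4‑one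
Conditions: p‑toluenesulfonic acid monohydrate (cat.), H2SO4 (cat.), pentane, reflux, Dean–Stark; crystallise from Et2O/pentane, −78 °C
Reagents that add atoms: pivaldehyde (2), CC(C)(C)C=O
Why: Acid‑catalysed acetalisation with water removal (Seebach dioxolanone formation); the new acetal centre is set relative to the lactate centre, the cis isomer being favoured (about 4:1) and enriched to >95:5 by crystallisation.

**Step 2**
Reactants: 3 (2R,5R)‑2‑tert‑butyl‑5‑methyl‑1,3‑dioxolan‑4‑one; 4 (E)‑3‑ethoxyprop‑2‑enoyl chloride; 5 dimethylamine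
Product: 8 (2R,5S)‑2‑tert‑butyl‑5‑[(E)‑3‑(dimethylamino)prop‑2‑enoyl]‑5‑methyl‑1,3‑dioxolan‑4‑one, via lithium enolate 6 (not isolated), via ethoxyenone 7 (not isolated)
Conditions: LiN(iPr)2 (1.05 equiv), THF, −78 °C; cannulate into 4 (1.2 equiv), THF, −78 °C; then Me2NH (2 M in THF, 2.5 equiv), −78 → 0 °C
Reagents that add atoms: (E)‑3‑ethoxyprop‑2‑enoyl chloride (4), CCO/C=C/C(=O)Cl; dimethylamine (5), CNC
Why: Seebach self‑regeneration of stereocentres: the planar enolate is C‑acylated anti to the tert‑butyl group, so the acyl group replaces the lactate hydrogen with retention and fixes the quaternary centre (later C7); conjugate addition–elimination of Me2NH on the β‑ethoxy enone then gives a vinylogous amide that is inert to the acetylide of step 4.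

**Step 3**
Reactants: 9 (R)‑pent‑4‑yn‑2‑ol; 10 chlorotriethylsilane
Product: 11 triethyl{[(2R)‑pent‑4‑yn‑2‑yl]oxy}silane
Conditions: Et3SiCl (1.1 equiv), imidazole (1.5 equiv), CH2Cl2, 0 °C → rt
Reagents that add atoms: chlorotriethylsilane (10), CC[Si](Cl)(CC)CC
Why: Standard silyl ether formation on oxygen; the carbinol stereocentre (later C3) is not touched.

**Step 4**
Reactants: 11 triethyl{[(2R)‑pent‑4‑yn‑2‑yl]oxy}silane; 8 (2R,5S)‑2‑tert‑butyl‑5‑[(E)‑3‑(dimethylamino)prop‑2‑enoyl]‑5‑methyl‑1,3‑dioxolan‑4‑one; 12 (9Z,12Z)‑octadeca‑9,12‑dienoyl chloride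
Product: 16 (1E,4S,9R)‑1‑(dimethylamino)‑4‑methyl‑3,5‑dioxo‑9‑(triethylsilyloxy)dec‑1‑en‑6‑yn‑4‑yl (9Z,12Z)‑octadeca‑9,12‑dienoate, via lithium acetylide 13 (not isolated), via hemiketal alkoxide 14 (not isolated), via tertiary alkoxide 15 (not isolated)
Conditions: 11 (1.1 equiv), n‑BuLi (1.05 equiv), THF, −78 °C; add 8, −78 °C, 1 h, then → −30 °C; then 12 (1.3 equiv), 4‑(dimethylamino)pyridine (0.1 equiv), −30 → 0 °C; pH 7 buffer
Reagents that add atoms: triethyl{[(2R)‑pent‑4‑yn‑2‑yl]oxy}silane (11), C#CC[C@@H](C)O[Si](CC)(CC)CC; (9Z,12Z)‑octadeca‑9,12‑dienoyl chloride (12), CCCCC/C=C\C/C=C\CCCCCCCC(=O)Cl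
Why: Acetylide addition to the activated (acylal‑type) lactone carbonyl gives a hemiketal alkoxide that collapses on warming with loss of pivaldehyde to the ynone and its tertiary lithium alkoxide, which is O‑acylated in the same pot (nucleophilic acyl substitution twice); no stereocentre is formed and no bond to the quaternary carbon is broken.

**Step 5**
Reactants: 16 (1E,4S,9R)‑1‑(dimethylamino)‑4‑methyl‑3,5‑dioxo‑9‑(triethylsilyloxy)dec‑1‑en‑6‑yn‑4‑yl (9Z,12Z)‑octadeca‑9,12‑dienoate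
Product: 19 (3R,7R)‑3,7‑dimethyl‑6,8‑dioxo‑3,4,7,8‑tetrahydro‑6H‑isochromen‑7‑yl (9Z,12Z)‑octadeca‑9,12‑dienoate, via hydroxy ynone 17 (not isolated), via aminodienone 18 (not isolated)
Conditions: AcOH–THF–H2O (3:1:1), 0.02 M, Ar, rt, 3 h; then 55 °C, 6–8 h
Reagents that add atoms: none
Why: Proposed new method: after acid hydrolysis of the silyl ether, the nucleophilic α‑carbon of the enaminone adds 6‑endo‑dig to the β‑carbon of the acid‑activated ynone (closest known reactions: the enamine‑to‑ynone Michael step of the Bohlmann–Rahtz synthesis, [5+1] double Michael annulations of diynones and amine‑mediated ynone cyclotrimerisation), proton transfer gives the aminomethylidene cyclohexenedione, and the side‑chain hydroxyl then displaces dimethylamine by conjugate addition–elimination (as in chromone formation from o‑hydroxyaryl enaminones) with AcOH trapping the amine; both stereocentres are already in place and untouched (C7 is quaternary and non‑enolisable, the C3–O bond is never broken).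

**Compound list**
1 | (R)‑lactic acid, (2R)‑2‑hydroxypropanoic acid | C[C@@H](O)C(=O)O | starting material
2 | pivaldehyde (2,2‑dimethylpropanal) | CC(C)(C)C=O | starting material
3 | (2R,5R)‑2‑tert‑butyl‑5‑methyl‑1,3‑dioxolan‑4‑one (cis) | C[C@H]1O[C@@H](C(C)(C)C)OC1=O | intermediate
4 | (E)‑3‑ethoxyprop‑2‑enoyl chloride | CCO/C=C/C(=O)Cl | starting material
5 | dimethylamine | CNC | starting material
6 | lithium (2R)‑2‑tert‑butyl‑5‑methyl‑2H‑1,3‑dioxol‑4‑olate | [Li+].CC1=C([O-])O[C@H](C(C)(C)C)O1 | intermediate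
7 | (2R,5S)‑2‑tert‑butyl‑5‑[(E)‑3‑ethoxyprop‑2‑enoyl]‑5‑methyl‑1,3‑dioxolan‑4‑one (acyl trans to tert‑butyl) | C[C@@]1(C(=O)/C=C/OCC)O[C@@H](C(C)(C)C)OC1=O | intermediate
8 | (2R,5S)‑2‑tert‑butyl‑5‑[(E)‑3‑(dimethylamino)prop‑2‑enoyl]‑5‑methyl‑1,3‑dioxolan‑4‑one | C[C@@]1(C(=O)/C=C/N(C)C)O[C@@H](C(C)(C)C)OC1=O | intermediate
9 | (R)‑pent‑4‑yn‑2‑ol | C[C@@H](O)CC#C | starting material
10 | chlorotriethylsilane | CC[Si](Cl)(CC)CC | starting material
11 | triethyl{[(2R)‑pent‑4‑yn‑2‑yl]oxy}silane | C#CC[C@@H](C)O[Si](CC)(CC)CC | intermediate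
12 | (9Z,12Z)‑octadeca‑9,12‑dienoyl chloride (linoleoyl chloride) | CCCCC/C=C\C/C=C\CCCCCCCC(=O)Cl | starting material
13 | lithium (4R)‑4‑(triethylsilyloxy)pent‑1‑yn‑1‑ide | [Li+].[C-]#CC[C@@H](C)O[Si](CC)(CC)CC | intermediate
14 | lithium hemiketal alkoxide: 13 added to the lactone carbonyl of 8 (4‑alkynyl‑1,3‑dioxolan‑4‑olate; ring centres as in 8; hemiketal carbon undefined) | [Li+].C[C@@]1(C(=O)/C=C/N(C)C)O[C@@H](C(C)(C)C)OC1([O-])C#CC[C@@H](C)O[Si](CC)(CC)CC | intermediate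
15 | lithium (1E,4S,9R)‑1‑(dimethylamino)‑4‑methyl‑3,5‑dioxo‑9‑(triethylsilyloxy)dec‑1‑en‑6‑yn‑4‑olate | [Li+].[O-][C@@](C)(C(=O)/C=C/N(C)C)C(=O)C#CC[C@@H](C)O[Si](CC)(CC)CC | intermediate
16 | (1E,4S,9R)‑1‑(dimethylamino)‑4‑methyl‑3,5‑dioxo‑9‑(triethylsilyloxy)dec‑1‑en‑6‑yn‑4‑yl (9Z,12Z)‑octadeca‑9,12‑dienoate | CCCCC/C=C\C/C=C\CCCCCCCC(=O)O[C@@](C)(C(=O)/C=C/N(C)C)C(=O)C#CC[C@@H](C)O[Si](CC)(CC)CC | intermediate
17 | (1E,4S,9R)‑1‑(dimethylamino)‑9‑hydroxy‑4‑methyl‑3,5‑dioxodec‑1‑en‑6‑yn‑4‑yl (9Z,12Z)‑octadeca‑9,12‑dienoate | CCCCC/C=C\C/C=C\CCCCCCCC(=O)O[C@@](C)(C(=O)/C=C/N(C)C)C(=O)C#CC[C@@H](C)O | intermediate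
18 | (1R)‑5‑[(dimethylamino)methylidene]‑4‑[(2R)‑2‑hydroxypropyl]‑1‑methyl‑2,6‑dioxocyclohex‑3‑en‑1‑yl (9Z,12Z)‑octadeca‑9,12‑dienoate (exocyclic C=C geometry not fixed) | CCCCC/C=C\C/C=C\CCCCCCCC(=O)O[C@@]1(C)C(=O)C(=CN(C)C)C(C[C@@H](C)O)=CC1=O | intermediate
19 | (3R,7R)‑3,7‑dimethyl‑6,8‑dioxo‑3,4,7,8‑tetrahydro‑6H‑isochromen‑7‑yl (9Z,12Z)‑octadeca‑9,12‑dienoate | CCCCC/C=C\C/C=C\CCCCCCCC(=O)O[C@]1(C)C(=O)C=C2C[C@@H](C)OC=C2C1=O | target

**Total step count:** 5. **Longest linear sequence:** 4 steps (1 → 2 → 4 → 5); step 3 is a one‑step side branch.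

**Three steps most likely to fail**

Step 5 is the least precedented. The 6‑endo‑dig carbon attack may be slow in aqueous acid, and it competes with hydrolysis of the enaminone and with attack through the enaminone oxygen. Fallback: setting out from 16, the carbocycle alone is closed by alkyne activation with the gold catalyst Ph3PAuNTf2 (5 mol %, CH2Cl2, rt; monovalent gold), giving the silyl‑protected aminodienone (1R)‑5‑[(dimethylamino)methylidene]‑1‑methyl‑2,6‑dioxo‑4‑[(2R)‑2‑(triethylsilyloxy)propyl]cyclohex‑3‑en‑1‑yl (9Z,12Z)‑octadeca‑9,12‑dienoate F1. HF·pyridine in THF then removes the silyl group and the freed alcohol closes the pyran through 18, coming back to the route at 19.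

Step 4 carries three risks. The hemiketal may collapse early, which lets the acetylide add twice or be consumed by pivaldehyde. The tertiary lithium alkoxide next to the ynone can close 5‑endo‑dig to a furanone or undergo a C‑to‑O acyl shift before it is acylated. The acid chloride can also attack the enaminone. Fallback: setting out from 8, the lactone is opened with Me2AlN(OMe)Me (from AlMe3 and MeNH(OMe)·HCl, CH2Cl2, 0 °C → rt) with loss of pivaldehyde to the hydroxy Weinreb amide (2S,4E)‑5‑(dimethylamino)‑2‑hydroxy‑N‑methoxy‑N,2‑dimethyl‑3‑oxopent‑4‑enamide F2. Its tertiary hydroxyl is acylated with 12 (Et3N, 4‑(dimethylamino)pyridine, CH2Cl2) to (2S,4E)‑5‑(dimethylamino)‑1‑[methoxy(methyl)amino]‑2‑methyl‑1,3‑dioxopent‑4‑en‑2‑yl (9Z,12Z)‑octadeca‑9,12‑dienoate F3. Acetylide 13 is then added to F3 at −78 °C; the chelated adduct releases the ynone only on work‑up, so no free alkoxide ever sits next to it. This comes back to the route at 16.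

Step 2 may give O‑acylation of the enolate instead of C‑acylation, and dimethylamine may open the lactone or cleave the new β‑keto lactone. Fallback: setting out from 3, the same enolate is added to acetaldehyde (aldol, anti to tert‑butyl) to give (2R,5S)‑2‑tert‑butyl‑5‑(1‑hydroxyethyl)‑5‑methyl‑1,3‑dioxolan‑4‑one F4 (carbinol epimers, both used). Dess–Martin periodinane oxidises it to (2R,5S)‑5‑acetyl‑2‑tert‑butyl‑5‑methyl‑1,3‑dioxolan‑4‑one F5. Condensation of the methyl ketone with N,N‑dimethylformamide dimethyl acetal (toluene, 80 °C) comes back to the route at 8.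

**Further compounds**
F1 | step 5 | (1R)‑5‑[(dimethylamino)methylidene]‑1‑methyl‑2,6‑dioxo‑4‑[(2R)‑2‑(triethylsilyloxy)propyl]cyclohex‑3‑en‑1‑yl (9Z,12Z)‑octadeca‑9,12‑dienoate | CCCCC/C=C\C/C=C\CCCCCCCC(=O)O[C@@]1(C)C(=O)C(=CN(C)C)C(C[C@@H](C)O[Si](CC)(CC)CC)=CC1=O
F2 | step 4 | (2S,4E)‑5‑(dimethylamino)‑2‑hydroxy‑N‑methoxy‑N,2‑dimethyl‑3‑oxopent‑4‑enamide | CON(C)C(=O)[C@@](C)(O)C(=O)/C=C/N(C)C
F3 | step 4 | (2S,4E)‑5‑(dimethylamino)‑1‑[methoxy(methyl)amino]‑2‑methyl‑1,3‑dioxopent‑4‑en‑2‑yl (9Z,12Z)‑octadeca‑9,12‑dienoate | CCCCC/C=C\C/C=C\CCCCCCCC(=O)O[C@@](C)(C(=O)/C=C/N(C)C)C(=O)N(C)OC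
F4 | step 2 | (2R,5S)‑2‑tert‑butyl‑5‑(1‑hydroxyethyl)‑5‑methyl‑1,3‑dioxolan‑4‑one (carbinol epimers) | C[C@@]1(C(C)O)O[C@@H](C(C)(C)C)OC1=O
F5 | step 2 | (2R,5S)‑5‑acetyl‑2‑tert‑butyl‑5‑methyl‑1,3‑dioxolan‑4‑one | C[C@@]1(C(C)=O)O[C@@H](C(C)(C)C)OC1=O
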